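The route rests on disconnecting the C3=C4 alkene of the 5,6-dihydro-2H-pyran-2-one ring, the enoate CH=CH between the lactone carbonyl C2 and the ring CH2 (C5). The key step is a ring-closing olefin metathesis run last. It exploits the fact that the ring oxygen O1 carries an acryloyl group and the adjacent carbinol carbon C6 an allyl group, so joining their terminal alkene carbons closes the six-membered lactone in one operation. All three stereocenters, the free hydroxyl, the allylic acetate and both E-alkenes are already in place. The precursor is an acyclic tetraene acrylate, built linearly by a CBS reduction, a 1,3-anti vinylogous Mukaiyama aldol and a Keck allylation.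

Key step: step 9

Assumption: the structure is taken as drawn, (S) at the lactone carbinol carbon C6, (R) at the free carbinol and (S) at the acetoxy carbon (an anti-1,3-diol monoacetate); ring atoms are numbered O1, C2(=O), C3, C4, C5, C6.

Step 1
Reactants: 1 benzaldehyde; 2 4,4-dimethoxybutan-2-one
Product: 4 (E)-5,5-dimethoxy-1-phenylpent-1-en-3-one, via aldol adduct 3 (not isolated)
Conditions: NaOH (aq), MeOH, 0 °C to rt
Reagents that add atoms: none
Why: Claisen–Schmidt condensation, in which the ketone should enolise at its unhindered methyl group, add to the non-enolisable aldehyde and dehydrate to the conjugated E-enone, with no stereocenter formed.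

Step 2
Reactants: 4 (E)-5,5-dimethoxy-1-phenylpent-1-en-3-one
Product: 5 (1E,3S)-5,5-dimethoxy-1-phenylpent-1-en-3-ol
Conditions: (R)-2-methyl-CBS-oxazaborolidine (20 mol%), catecholborane, toluene, −78 °C; MeOH quench
Reagents that add atoms: none
Why: CBS reduction, in which the oxazaborolidine–borane complex binds the ketone with the styryl group as the large substituent and delivers hydride to one face only (1,2-reduction), so the (S)-carbinol is set by catalyst control.

Step 3
Reactants: 5 (1E,3S)-5,5-dimethoxy-1-phenylpent-1-en-3-ol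
Product: 6 (1E,3S)-5,5-dimethoxy-1-phenylpent-1-en-3-yl acetate
Conditions: Ac2O, pyridine, DMAP (cat.), CH2Cl2, 0 °C to rt
Reagents that add atoms: acetic anhydride CC(=O)OC(C)=O
Why: DMAP-catalysed acylation of the only hydroxyl group, which places the acetate on its final oxygen before any other hydroxyl exists and leaves the stereocenter untouched.

Step 4
Reactants: 6 (1E,3S)-5,5-dimethoxy-1-phenylpent-1-en-3-yl acetate
Product: 7 (1E,3S)-5-oxo-1-phenylpent-1-en-3-yl acetate
Conditions: PPTS (cat.), acetone/H2O, 40 °C; used crude
Reagents that add atoms: water O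
Why: Mild acid-catalysed acetal hydrolysis, which should free the aldehyde without cleaving the ester; the β-acetoxy aldehyde is carried on without chromatography to avoid β-elimination.

Step 5
Reactants: 7 (1E,3S)-5-oxo-1-phenylpent-1-en-3-yl acetate; 8 (E)-1-(trimethylsilyloxy)buta-1,3-diene
Product: 9 (1E,3S,5R,7E)-5-hydroxy-9-oxo-1-phenylnona-1,7-dien-3-yl acetate
Conditions: BF3·OEt2, CH2Cl2, −78 °C; aq. NaHCO3 work-up
Reagents that add atoms: none
Why: Vinylogous Mukaiyama aldol, in which the γ-carbon of the silyl dienol ether attacks the BF3-activated aldehyde to give the E-enal directly, and the β-acetoxy stereocenter should direct 1,3-anti addition through the open, non-chelated, dipole-minimised transition state, setting the (5R)-carbinol.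

Step 6
Reactants: 9 (1E,3S,5R,7E)-5-hydroxy-9-oxo-1-phenylnona-1,7-dien-3-yl acetate
Product: 10 (1E,3S,5R,7E)-9-oxo-1-phenyl-5-(triethylsilyloxy)nona-1,7-dien-3-yl acetate
Conditions: Et3SiCl, imidazole, CH2Cl2, 0 °C
Reagents that add atoms: chlorotriethylsilane CC[Si](Cl)(CC)CC
Why: Silylation of the only hydroxyl group, so that the carbinol made in the next step can be acylated alone.

Step 7
Reactants: 10 (1E,3S,5R,7E)-9-oxo-1-phenyl-5-(triethylsilyloxy)nona-1,7-dien-3-yl acetate
Product: 11 (1E,3S,5R,7E,9S)-9-hydroxy-1-phenyl-5-(triethylsilyloxy)dodeca-1,7,11-trien-3-yl acetate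
Conditions: allylSnBu3, Ti(OiPr)4 (10 mol%), (S)-BINOL (20 mol%), 4 Å molecular sieves, CH2Cl2, −20 °C; aq. NaHCO3 work-up
Reagents that add atoms: allyltributylstannane C=CC[Sn](CCCC)(CCCC)CCCC
Why: Keck asymmetric allylation, in which the chiral BINOL–titanium Lewis acid activates the enal for 1,2-addition of the allylstannane to its Si face, so the (9S)-carbinol is set by catalyst control, independent of the remote stereocenters.

Step 8
Reactants: 11 (1E,3S,5R,7E,9S)-9-hydroxy-1-phenyl-5-(triethylsilyloxy)dodeca-1,7,11-trien-3-yl acetate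
Product: 13 (1E,3S,5R,7E,9S)-3-acetoxy-5-hydroxy-1-phenyldodeca-1,7,11-trien-9-yl prop-2-enoate, via silyl ether acrylate 12 (not isolated)
Conditions: acryloyl chloride, iPr2NEt, CH2Cl2, −20 to 0 °C; then HF·pyridine, THF, 0 °C to rt
Reagents that add atoms: acryloyl chloride C=CC(=O)Cl
Why: Acylation of the sole free hydroxyl group followed by fluoride cleavage of the triethylsilyl ether in the same pot, under buffered conditions that should leave the acetate and acrylate in place and not promote acetyl migration.

Step 9
Reactants: 13 (1E,3S,5R,7E,9S)-3-acetoxy-5-hydroxy-1-phenyldodeca-1,7,11-trien-9-yl prop-2-enoate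
Product: 14 (1E,3S,5R,7E)-5-hydroxy-8-[(2S)-6-oxo-3,6-dihydro-2H-pyran-2-yl]-1-phenylocta-1,7-dien-3-yl acetate (target)
Conditions: second-generation Grubbs catalyst (H2IMes)(PCy3)Cl2Ru=CHPh (5 mol%), CH2Cl2 (3 mM), 40 °C
Reagents that add atoms: none
Why: Ring-closing olefin metathesis: the ruthenium benzylidene should initiate at the monosubstituted allyl alkene, the resulting alkylidene on C4 undergoes intramolecular [2+2] cycloaddition with the acrylate C=C, and cycloreversion of the ruthenacyclobutane forms the C3=C4 bond and releases Ru=CH2, with loss of ethene making the closure irreversible. The closest known reaction type is the ring-closing metathesis of homoallylic alcohol acrylates to 5,6-dihydro-2H-pyran-2-ones. The one ring that closes is the six-membered lactone (O1, C2, C3, C4, C5, C6), closed by alkene–alkene metathesis between two chain ends tethered through O1–C6, and the ring size forces the Z geometry of the new alkene. No stereocenter is created, and C6, the free carbinol and the acetoxy carbinol are not touched under these neutral conditions, so no epimerisation or acetyl migration is expected. The step needs chemoselectivity for the two terminal alkenes over the two E-disubstituted alkenes; this is secured because initiation is fastest at the unhindered allyl group and the alkylidene on C4 has only one low-strain partner, since closure onto the neighbouring C=C would give a cyclobutene and closure onto the styrenyl alkene a ten-membered ring. High dilution should suppress dimerisation, and the free hydroxyl and both esters are tolerated by the catalyst.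

Compound list
1 | benzaldehyde | O=Cc1ccccc1 | starting material
2 | 4,4-dimethoxybutan-2-one | CC(=O)CC(OC)OC | starting material
3 | 5-hydroxy-1,1-dimethoxy-5-phenylpentan-3-one (racemic aldol adduct, not isolated) | COC(OC)CC(=O)CC(O)c1ccccc1 | intermediate
4 | (E)-5,5-dimethoxy-1-phenylpent-1-en-3-one | COC(OC)CC(=O)/C=C/c1ccccc1 | intermediate
5 | (1E,3S)-5,5-dimethoxy-1-phenylpent-1-en-3-ol | O[C@H](/C=C/c1ccccc1)CC(OC)OC | intermediate
6 | (1E,3S)-5,5-dimethoxy-1-phenylpent-1-en-3-yl acetate | CC(=O)O[C@H](/C=C/c1ccccc1)CC(OC)OC | intermediate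
7 | (1E,3S)-5-oxo-1-phenylpent-1-en-3-yl acetate | CC(=O)O[C@H](/C=C/c1ccccc1)CC=O | intermediate
8 | (E)-1-(trimethylsilyloxy)buta-1,3-diene | C=C/C=C/O[Si](C)(C)C | starting material
9 | (1E,3S,5R,7E)-5-hydroxy-9-oxo-1-phenylnona-1,7-dien-3-yl acetate | CC(=O)O[C@H](/C=C/c1ccccc1)C[C@H](O)C/C=C/C=O | intermediate
10 | (1E,3S,5R,7E)-9-oxo-1-phenyl-5-(triethylsilyloxy)nona-1,7-dien-3-yl acetate | CC(=O)O[C@H](/C=C/c1ccccc1)C[C@H](O[Si](CC)(CC)CC)C/C=C/C=O | intermediate
11 | (1E,3S,5R,7E,9S)-9-hydroxy-1-phenyl-5-(triethylsilyloxy)dodeca-1,7,11-trien-3-yl acetate | CC(=O)O[C@H](/C=C/c1ccccc1)C[C@H](O[Si](CC)(CC)CC)C/C=C/[C@@H](O)CC=C | intermediate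
12 | (1E,3S,5R,7E,9S)-3-acetoxy-1-phenyl-5-(triethylsilyloxy)dodeca-1,7,11-trien-9-yl prop-2-enoate (not isolated) | CC(=O)O[C@H](/C=C/c1ccccc1)C[C@H](O[Si](CC)(CC)CC)C/C=C/[C@@H](OC(=O)C=C)CC=C | intermediate
13 | (1E,3S,5R,7E,9S)-3-acetoxy-5-hydroxy-1-phenyldodeca-1,7,11-trien-9-yl prop-2-enoate | CC(=O)O[C@H](/C=C/c1ccccc1)C[C@H](O)C/C=C/[C@@H](OC(=O)C=C)CC=C | intermediate
14 | (1E,3S,5R,7E)-5-hydroxy-8-[(2S)-6-oxo-3,6-dihydro-2H-pyran-2-yl]-1-phenylocta-1,7-dien-3-yl acetate | CC(=O)O[C@H](/C=C/c1ccccc1)C[C@H](O)C/C=C/[C@@H]1CC=CC(=O)O1 | target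

Total step count: 9. Longest linear sequence: 9 steps (1 and 2 to 14).

Steps most likely to fail

Step 5. The risks are incomplete 1,3-anti facial control in the addition to the β-acetoxy aldehyde, loss of acetic acid from the aldehyde by β-elimination, and Lewis-acid ionisation of the allylic acetate. The fallback sets out from compound 2 and comes back at compound 10; it builds the free carbinol by intramolecular hydride delivery instead of an aldol addition and never passes through aldehyde 7. Compound 2 is converted to its diisopinocampheylboron enolate (Ipc2BCl, in the antipode that gives the (5S) adduct, Et3N, Et2O, −78 °C) and added to (E)-cinnamaldehyde to give (5S,6E)-5-hydroxy-1,1-dimethoxy-7-phenylhept-6-en-3-one F1. Any minor enantiomer carried forward becomes a separable diastereomer at the catalyst-controlled allylation of step 7. An Evans–Tishchenko reduction (acetaldehyde, SmI2 15 mol%, THF, −10 °C) then transfers hydride from the samarium-bound hemiacetal to the ketone. This should give the anti product with the acetate on the original hydroxyl, (1E,3S,5S)-5-hydroxy-7,7-dimethoxy-1-phenylhept-1-en-3-yl acetate F2. Silylation (Et3SiCl, imidazole) gives (1E,3S,5S)-7,7-dimethoxy-1-phenyl-5-(triethylsilyloxy)hept-1-en-3-yl acetate F3. The acetal is cleaved without loss of the silyl ether (Et3SiOTf, 2,4,6-collidine, CH2Cl2, 0 °C; then H2O) to (1E,3S,5S)-7-oxo-1-phenyl-5-(triethylsilyloxy)hept-1-en-3-yl acetate F4. Wittig olefination with (triphenylphosphoranylidene)acetaldehyde (toluene, 80 °C) gives the E-enal 10.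

Step 7. The risks are insufficient facial selectivity at a carbonyl remote from the existing stereocenters and slow catalyst turnover caused by the Lewis-basic ester and silyl ether. The fallback sets out from compound 10 and comes back at compound 11; it sets the carbinol by ketone reduction instead of carbonyl addition. Uncatalysed allylboration (allylboronic acid pinacol ester, CH2Cl2, rt) gives the C9-epimeric alcohol mixture (1E,3S,5R,7E,9RS)-9-hydroxy-1-phenyl-5-(triethylsilyloxy)dodeca-1,7,11-trien-3-yl acetate F5. Buffered Dess–Martin oxidation (NaHCO3, CH2Cl2, 0 °C) gives the enone (1E,3S,5R,7E)-9-oxo-1-phenyl-5-(triethylsilyloxy)dodeca-1,7,11-trien-3-yl acetate F6. CBS reduction ((R)-2-methyl-CBS-oxazaborolidine, catecholborane, toluene, −78 °C), with the alkenyl group as the large substituent, should give 11.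

Step 9. The risks are secondary metathesis of the liberated Ru=CH2 at the two internal alkenes (chain cleavage and loss of the styrenyl end), dimerisation through the allyl group, and slowing of ring closure by chelation of the alkylidene to the free hydroxyl. The fallback sets out from compound 12, isolated by aqueous work-up of the acylation instead of being desilylated in the pot, and comes back at compound 14; the ring is closed on the protected substrate and the hydroxyl is freed afterwards. Ring-closing metathesis of 12 (second-generation Grubbs catalyst, Ti(OiPr)4 as additive, CH2Cl2, high dilution, 40 °C) gives the lactone (1E,3S,5R,7E)-8-[(2S)-6-oxo-3,6-dihydro-2H-pyran-2-yl]-1-phenyl-5-(triethylsilyloxy)octa-1,7-dien-3-yl acetate F7. Desilylation (HF·pyridine, THF, 0 °C) gives 14.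

Further compounds
F1 | step 5 | (5S,6E)-5-hydroxy-1,1-dimethoxy-7-phenylhept-6-en-3-one | O[C@H](/C=C/c1ccccc1)CC(=O)CC(OC)OC
F2 | step 5 | (1E,3S,5S)-5-hydroxy-7,7-dimethoxy-1-phenylhept-1-en-3-yl acetate | CC(=O)O[C@H](/C=C/c1ccccc1)C[C@H](O)CC(OC)OC
F3 | step 5 | (1E,3S,5S)-7,7-dimethoxy-1-phenyl-5-(triethylsilyloxy)hept-1-en-3-yl acetate | CC(=O)O[C@H](/C=C/c1ccccc1)C[C@H](O[Si](CC)(CC)CC)CC(OC)OC
F4 | step 5 | (1E,3S,5S)-7-oxo-1-phenyl-5-(triethylsilyloxy)hept-1-en-3-yl acetate | CC(=O)O[C@H](/C=C/c1ccccc1)C[C@H](O[Si](CC)(CC)CC)CC=O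
F5 | step 7 | (1E,3S,5R,7E,9RS)-9-hydroxy-1-phenyl-5-(triethylsilyloxy)dodeca-1,7,11-trien-3-yl acetate | CC(=O)O[C@H](/C=C/c1ccccc1)C[C@H](O[Si](CC)(CC)CC)C/C=C/C(O)CC=C
F6 | step 7 | (1E,3S,5R,7E)-9-oxo-1-phenyl-5-(triethylsilyloxy)dodeca-1,7,11-trien-3-yl acetate | CC(=O)O[C@H](/C=C/c1ccccc1)C[C@H](O[Si](CC)(CC)CC)C/C=C/C(=O)CC=C
F7 | step 9 | (1E,3S,5R,7E)-8-[(2S)-6-oxo-3,6-dihydro-2H-pyran-2-yl]-1-phenyl-5-(triethylsilyloxy)octa-1,7-dien-3-yl acetate | CC(=O)O[C@H](/C=C/c1ccccc1)C[C@H](O[Si](CC)(CC)CC)C/C=C/[C@@H]1CC=CC(=O)O1
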